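Atom numbering used throughout: ring O1–O2–C3–C4–C5–C6; acid arm C1 (CO2H)–C2 on C3; chain C7–C16 on C6 with the phenyl ring on C16; methyl groups on C4, C6 and C8. The target is 2-[(3S,4R,6S)-3-hydroxy-4,6-dimethyl-6-[(2R)-2-methyl-10-phenyldecyl]-1,2-dioxan-3-yl]acetic acid (20).

## The problem

Compound 20 is a single six-membered ring, a 1,2-dioxan-3-ol, carrying an open chain; nothing is fused, so the whole difficulty lies in the peroxide ring and its three stereocentres. The O1–O2 bond forbids hydrogenation, dissolving metals, silane/acid reduction and low-valent metals once the ring exists. C3 is a masked ketone β to the C1 acid, so whenever the hemiketal opens with the acid free the molecule is a β-keto acid that can lose C1; the acid must therefore appear last and near neutral pH. C8 sits alone in the chain, cannot be corrected later (a C8 epimer would be practically inseparable) and must be brought in with high enantiopurity. C3 is anomeric and equilibrates, and C4 is α to the masked ketone and equilibrates through the open hydroperoxy ketone. In the chair, 20 is the isomer with axial OH, equatorial arm, equatorial C4 methyl, equatorial chain and axial methyl at C6, so C3 can be left to thermodynamics and C4 is an equilibrating centre that can be recycled. C6 is a fully substituted peroxide carbon, fixed for good when C6–O1 forms and too far from C8 to be steered by it; this is the centre no simple plan controls. The enabling feature is that C3/C4 become the ketone and α-carbon of a 1,3-dicarbonyl once a temporary ester sits on C4, C5/C6 are the carbons of a 1,1-disubstituted alkene, and O1–O2 is molecular oxygen; C2 must not lie between two carbonyls at that moment, so C1 has to enter below the acid oxidation level.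

## Retrosynthesis

**20 from 18.** No skeletal bond is cut; C1 is taken back from the acid to the primary alcohol of diol 18. This keeps the latent β-keto acid out of every acidic or radical step. The forward reaction must oxidise CH2OH to CO2H in the presence of the tertiary hemiketal OH, the peroxide and the benzylic chain, and must not let aldehyde 19 accumulate.

**18 from 16.** A tert-butyl ester is put back on C4 and the C1 oxygen is capped as a tert-butyl ether. Both groups fall in one acid treatment, so the temporary ester costs no separate deprotection. The forward step cleaves both groups, lets acid 17 lose CO2, and leaves C3 and C4 to equilibrate. Compound 18 is neutral and one near-neutral step from 20, so the diastereomers are separated here.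

**16 from 9 and 14 with O2.** Three bonds are cut at once: C4–C5, C6–O1 and C3–O2. The neighbouring cuts (C6–O1 alone; C5–C6 with C3–O2; oxygen insertion into a C3–C6 bond) all need a more elaborate precursor. This cut divides the molecule into alkene 9 and keto ester 14, each reachable in at most four steps, and uses a known annulation of 2-substituted β-keto esters with 1,1-disubstituted alkenes. The forward reaction must oxidise only C4–H and add at the alkene CH2. It cannot control C6, which is accepted and paid for by a separation.

**14 from 10 and 11.** The C3–C4 bond is cut as a crossed Claisen acylation of the enolate of 11 by acid 10. A tert-butyl ether is preferred to an alkene mask for C1–C2: an alkene in the dicarbonyl partner would compete for the C4 radical and, as a β,γ-unsaturated ketone, could drift into conjugation each time the hemiketal opens. It is preferred to a silyl ether because it leaves in the same step as the ester.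

**9 from 6 and 7.** The C9–C10 bond is cut as a copper-catalysed coupling of tosylate 6 with the Grignard reagent 8 made from bromide 7. The stereocentre and the finished 1,1-disubstituted alkene stay in a five-carbon piece, and the long chain comes from a plain ω-phenylalkyl bromide.

**6 from 1 and 2.** Tosylate 6 comes from alcohol 5, and 5 from imide 4 by reductive removal of the auxiliary. The C7–C8 bond of 4 is cut as an auxiliary-controlled alkylation of 1 with methallyl bromide 2. This sets C8 with a diastereomer that can be purified, and delivers the alkene without a separate olefination; a chiral-pool terpene start would give variable enantiopurity and a longer sequence.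

## Roads not taken

**Alternative 1:** Cycloperoxymercuration cuts only C6–O1.
- Forward step: the open-chain precursor A1 carries C3 as a hydroperoxy methyl ketal and an (E)-C6=C7 alkene. Hg(OAc)2 (divalent mercury) activates the alkene, the terminal peroxide oxygen attacks the more substituted C6 in a 6-exo closure through a chair, and organomercurial A2 results.
- Merits: the chair can relay the C4 configuration to C6, which the chosen plan cannot do. If C4 were set by asymmetric synthesis, every centre would be controlled. C1 is at the ester level from the start and no decarboxylation is needed.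
- Weak points: demercuration of A2 with NaBH4 passes through a C7 radical β to the peroxide, which can attack the O–O bond and give an epoxide. Mercury is stoichiometric. Making the C3 hydroperoxy ketal from a β-keto ester invites epimerisation at C4, the very control element. The product is a methyl ketal and methyl ester, so two more unmasking steps follow, and the ketal-to-hemiketal hydrolysis is uncertain. A1 itself needs a long linear synthesis.
- Comparison: this road is better on C6 control. The chosen plan sets against it an eight-step route, no mercury, no radical generated next to the peroxide, and direct formation of the hemiketal.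

**Alternative 2:** A formal [3+3] annulation cuts C5–C6 and C3–O2.
- Forward step: silylperoxy ketal A3 is ionised by a Lewis acid such as Me3SiOTf to a C6 peroxycarbenium ion. The CH2 carbon of siloxycyclopropane A4 attacks it, the ring opens to a C3 oxocarbenium ion, and the peroxide oxygen closes to A5.
- Merits: convergent; C4 carries hydrogen from the start, so no temporary ester and no decarboxylation are needed. That is a real advantage over the chosen plan.
- Weak points: this annulation is not an established reaction; such cations are known to give five-membered peroxides or open-chain products with π-nucleophiles. Ketone-derived peroxycarbenium ions are prone to Criegee- or Hock-type fragmentation. C6 is a planar cation, so it is as uncontrolled as in the chosen plan. A4 needs its own synthesis, and A5 still requires two desilylations and the same final oxidation.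
- Comparison: the stereochemical outcome is the same and one correction step is saved, but the key step is unprecedented, whereas the chosen key step is a known reaction type.

**Alternative 3:** Oxygen insertion into a cyclobutanol cuts the C3–C6 bond in the forward direction.
- Forward step: cyclobutanone A6 takes up an acetate ester enolate to give cyclobutanol A7. Co(acac)2 (divalent cobalt) and O2 generate the C3 alkoxy radical, β-scission releases the tertiary C6 radical, O2 is captured and the hydroperoxide closes on the new ketone to give A8, the tert-butyl ester of 20.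
- Merits: the reaction type is known. C1 enters as an ester because no enolate is oxidised, C4 carries hydrogen from the start, and A8 is one deprotection from 20. In these respects it is better than the chosen plan.
- Weak points: A6 needs the quaternary carbon α to the carbonyl, the opposite of what ketene–alkene cycloadditions deliver, so the ring must be built in several steps. C6 again passes through a free radical and is uncontrolled. The alkoxy radical can also cleave toward C4 or expel the stabilised ester-bearing arm. The last step would expose the free latent β-keto acid to strong acid.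
- Comparison: the chosen plan sets against it a shorter access to both fragments and a buffered, near-neutral final step.

Key step: step 6

Remark 1: 16 and its precursors 15 and 17 are diastereomer mixtures; name and SMILES show the isomer whose ring centres map onto 20, and the accompanying isomers are stated in the steps.
Remark 2: (7-bromoheptyl)benzene 7 and 3-(tert-butoxy)propanoic acid 10 are taken as catalogue chemicals.

## Route

Step 1
Reactants: 1 (4R)-4-benzyl-3-propanoyl-1,3-oxazolidin-2-one; 2 3-bromo-2-methylprop-1-ene
Product: 4 (4R)-4-benzyl-3-[(2S)-2,4-dimethylpent-4-enoyl]-1,3-oxazolidin-2-one, via sodium Z-enolate 3 (not isolated)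
Conditions: NaHMDS, THF, −78 °C; then 2, −78 → −40 °C
Reagents that add atoms: none
Why: Evans asymmetric alkylation: the chelated Z-enolate 3 is alkylated by SN2 on the face away from the benzyl group, which sets the future C8 (2S in 4); the minor diastereomer is removed by chromatography or crystallisation.

Step 2
Reactants: 4 (4R)-4-benzyl-3-[(2S)-2,4-dimethylpent-4-enoyl]-1,3-oxazolidin-2-one
Product: 5 (2S)-2,4-dimethylpent-4-en-1-ol
Conditions: LiBH4, MeOH (1.1 equiv), Et2O, 0 °C
Reagents that add atoms: none
Why: Reductive cleavage of the N-acyl oxazolidinone by hydride at the exocyclic carbonyl; the α-centre is not enolised and the auxiliary is recovered.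

Step 3
Reactants: 5 (2S)-2,4-dimethylpent-4-en-1-ol
Product: 6 (2S)-2,4-dimethylpent-4-en-1-yl 4-methylbenzenesulfonate
Conditions: TsCl, Et3N, DMAP (cat.), CH2Cl2, 0 °C → rt
Reagents that add atoms: 4-methylbenzenesulfonyl chloride, Cc1ccc(cc1)S(=O)(=O)Cl
Why: Sulfonylation of a primary alcohol; no bond to the stereocentre is touched.

Step 4
Reactants: 6 (2S)-2,4-dimethylpent-4-en-1-yl 4-methylbenzenesulfonate; 7 (7-bromoheptyl)benzene
Product: 9 (4R)-2,4-dimethyl-12-phenyldodec-1-ene, via Grignard reagent 8 (not isolated)
Conditions: 7, Mg, THF, 40 °C; then 6, Li2CuCl4 (3 mol %), THF, −20 °C → rt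
Reagents that add atoms: none
Why: Kochi-type copper-catalysed sp3–sp3 coupling of a primary Grignard reagent with a primary tosylate; the stereocentre is β to the reacting carbon and is untouched (S becomes R only through the priority change).

Step 5
Reactants: 10 3-(tert-butoxy)propanoic acid; 11 tert-butyl propanoate
Product: 14 tert-butyl 5-(tert-butoxy)-2-methyl-3-oxopentanoate (racemic), via acyl imidazole 12 (not isolated), via lithium enolate 13 (not isolated)
Conditions: 10, 1,1'-carbonyldiimidazole (CDI), THF, rt; 11 (2.2 equiv), LDA (2.2 equiv), THF, −78 °C; then 12 added, −78 → −40 °C; aq NH4Cl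
Reagents that add atoms: none
Why: Crossed Claisen condensation (C-acylation of an ester enolate by an N-acyl imidazole); the second equivalent of enolate deprotonates 14 and so prevents a second addition; the α-centre of 14 is labile and its configuration is irrelevant.

Step 6
Reactants: 9 (4R)-2,4-dimethyl-12-phenyldodec-1-ene; 14 tert-butyl 5-(tert-butoxy)-2-methyl-3-oxopentanoate
Product: 16 tert-butyl (3S,4S,6S)-3-(2-tert-butoxyethyl)-3-hydroxy-4,6-dimethyl-6-[(2R)-2-methyl-10-phenyldecyl]-1,2-dioxane-4-carboxylate (drawn isomer; obtained with its C6 and C4 epimers), via hydroperoxy keto ester 15 (not isolated)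
Conditions: Mn(OAc)3·2H2O (0.2 equiv), 14 (2 equiv), AcOH, O2 (1 atm), 23 °C
Reagents that add atoms: dioxygen, O=O
Why: Mn(OAc)3 (trivalent manganese) forms the manganese enolate of 14 at its only doubly activated position and oxidises it to the electrophilic C4 radical, which adds to the unsubstituted alkene carbon of 9 (C4–C5) to give the tertiary C6 radical. This radical is captured by O2 (C6–O1), the peroxyl radical is reduced by Mn(OAc)2 (divalent manganese, which returns the trivalent oxidant, so the metal is catalytic) to hydroperoxide 15, and the hydroperoxide oxygen adds to the C3 ketone (C3–O2). The closest known reaction type is the aerobic manganese-acetate annulation of 2-substituted 1,3-dicarbonyl compounds with 1,1-disubstituted alkenes to 1,2-dioxan-3-ols. The one ring closes by a polar 6-exo-trig addition of the hydroperoxide to the ketone carbonyl, which is reversible, so C3 settles with the anomeric hydroxyl axial. C6 forms when O2 meets an open-chain tertiary radical whose only stereocentre (C8) lies two bonds away on a flexible chain, so nothing controls it and both C6 epimers are expected in similar amounts; C4 is quaternary here and its configuration is erased in step 7. The step needs site selectivity in the oxidation, secured because only C4–H lies between two carbonyls while C2–H2 is singly activated and the tert-butyl ether is inert to radicals and to AcOH. It also needs regioselective addition, secured by the polarity match of the electrophilic radical with the electron-rich CH2 terminus and by the tertiary adduct radical. Keto ester 14 is used in excess because 9 is the valuable partner.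

Step 7
Reactants: 16 tert-butyl 3-(2-tert-butoxyethyl)-3-hydroxy-4,6-dimethyl-6-[(2R)-2-methyl-10-phenyldecyl]-1,2-dioxane-4-carboxylate (diastereomer mixture from step 6)
Product: 18 (3S,4R,6S)-3-(2-hydroxyethyl)-4,6-dimethyl-6-[(2R)-2-methyl-10-phenyldecyl]-1,2-dioxan-3-ol, via hydroxy acid 17 (not isolated)
Conditions: TFA/CH2Cl2/H2O (10:10:1), 0 °C → rt; then toluene, 45 °C; preparative HPLC
Reagents that add atoms: none
Why: Proposed new method: decarboxylation of a β-keto acid whose ketone is masked as a cyclic peroxy hemiketal has no direct precedent known to the proposer; in wet TFA both tert-butyl groups leave as 2-methylpropene, the hemiketal of 17 equilibrates with the open hydroperoxy β-keto acid, and this should lose CO2 through the usual six-membered transition state to an enol that ketonises and recloses (a second channel is CO2 loss from the C3 peroxycarbenium ion to a cyclic enol peroxide that water rehydrates); the closest known reaction types are the TFA dealkoxycarbonylation of α,α-disubstituted tert-butyl β-keto esters and the decarboxylation of lactol-masked β-keto acids; C3 is set by the anomeric preference for axial OH, C4 equilibrates through the open ketone toward the equatorial methyl, the 6S isomer is separated from the 6R series by HPLC, and C4-epimeric 6S material can be returned to the acid for re-equilibration.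

Step 8
Reactants: 18 (3S,4R,6S)-3-(2-hydroxyethyl)-4,6-dimethyl-6-[(2R)-2-methyl-10-phenyldecyl]-1,2-dioxan-3-ol
Product: 20 2-[(3S,4R,6S)-3-hydroxy-4,6-dimethyl-6-[(2R)-2-methyl-10-phenyldecyl]-1,2-dioxan-3-yl]acetic acid, via aldehyde 19 (not isolated)
Conditions: 2,2,6,6-tetramethylpiperidin-1-oxyl (TEMPO, 7 mol %), NaOCl (2 mol %), NaClO2 (2 equiv), MeCN/sodium phosphate buffer pH 6.7, 23–35 °C
Reagents that add atoms: sodium chlorite, [Na+].[O-]Cl=O
Why: Oxoammonium-catalysed oxidation of the primary alcohol to aldehyde 19, which chlorite converts at once to the acid (Pinnick-type step); the tertiary hemiketal OH cannot be oxidised, peroxide and arene are inert to these oxidants, and the near-neutral buffer keeps the ring closed so the ring stereocentres persist.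

## Compound list

1 | (4R)-4-benzyl-3-propanoyl-1,3-oxazolidin-2-one | CCC(=O)N1[C@H](Cc2ccccc2)COC1=O | starting material
2 | 3-bromo-2-methylprop-1-ene | CC(=C)CBr | starting material
3 | sodium (Z)-enolate of 1 | C/C=C(\[O-])N1[C@H](Cc2ccccc2)COC1=O.[Na+] | intermediate (not isolated)
4 | (4R)-4-benzyl-3-[(2S)-2,4-dimethylpent-4-enoyl]-1,3-oxazolidin-2-one | C[C@@H](CC(C)=C)C(=O)N1[C@H](Cc2ccccc2)COC1=O | intermediate
5 | (2S)-2,4-dimethylpent-4-en-1-ol | C[C@H](CO)CC(C)=C | intermediate
6 | (2S)-2,4-dimethylpent-4-en-1-yl 4-methylbenzenesulfonate | C[C@H](COS(=O)(=O)c1ccc(C)cc1)CC(C)=C | intermediate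
7 | (7-bromoheptyl)benzene | BrCCCCCCCc1ccccc1 | starting material
8 | (7-phenylheptyl)magnesium bromide | Br[Mg]CCCCCCCc1ccccc1 | intermediate (not isolated)
9 | (4R)-2,4-dimethyl-12-phenyldodec-1-ene | C[C@H](CCCCCCCCc1ccccc1)CC(C)=C | intermediate
10 | 3-(tert-butoxy)propanoic acid | CC(C)(C)OCCC(=O)O | starting material
11 | tert-butyl propanoate | CCC(=O)OC(C)(C)C | starting material
12 | 3-(tert-butoxy)-1-(1H-imidazol-1-yl)propan-1-one | CC(C)(C)OCCC(=O)n1ccnc1 | intermediate (not isolated)
13 | lithium enolate of tert-butyl propanoate | CC=C([O-])OC(C)(C)C.[Li+] | intermediate (not isolated)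
14 | tert-butyl 5-(tert-butoxy)-2-methyl-3-oxopentanoate (racemic) | CC(C(=O)OC(C)(C)C)C(=O)CCOC(C)(C)C | intermediate
15 | tert-butyl (2S,4S,6R)-2-[3-(tert-butoxy)propanoyl]-4-hydroperoxy-2,4,6-trimethyl-14-phenyltetradecanoate (drawn isomer; with its C2 and C4 epimers) | C[C@H](CCCCCCCCc1ccccc1)C[C@@](OO)(C)C[C@@](C(=O)OC(C)(C)C)(C)C(=O)CCOC(C)(C)C | intermediate (not isolated)
16 | tert-butyl (3S,4S,6S)-3-(2-tert-butoxyethyl)-3-hydroxy-4,6-dimethyl-6-[(2R)-2-methyl-10-phenyldecyl]-1,2-dioxane-4-carboxylate (drawn isomer; with its C6 and C4 epimers) | C[C@H](CCCCCCCCc1ccccc1)C[C@@]1(C)C[C@@](C(=O)OC(C)(C)C)(C)[C@](O)(CCOC(C)(C)C)OO1 | intermediate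
17 | (3S,4S,6S)-3-hydroxy-3-(2-hydroxyethyl)-4,6-dimethyl-6-[(2R)-2-methyl-10-phenyldecyl]-1,2-dioxane-4-carboxylic acid (drawn isomer; with its C6 and C4 epimers) | C[C@H](CCCCCCCCc1ccccc1)C[C@@]1(C)C[C@@](C(=O)O)(C)[C@](O)(CCO)OO1 | intermediate (not isolated)
18 | (3S,4R,6S)-3-(2-hydroxyethyl)-4,6-dimethyl-6-[(2R)-2-methyl-10-phenyldecyl]-1,2-dioxan-3-ol | C[C@H](CCCCCCCCc1ccccc1)C[C@@]1(C)C[C@@H](C)[C@](O)(CCO)OO1 | intermediate
19 | 2-[(3S,4R,6S)-3-hydroxy-4,6-dimethyl-6-[(2R)-2-methyl-10-phenyldecyl]-1,2-dioxan-3-yl]acetaldehyde | C[C@H](CCCCCCCCc1ccccc1)C[C@@]1(C)C[C@@H](C)[C@](O)(CC=O)OO1 | intermediate (not isolated)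
20 | 2-[(3S,4R,6S)-3-hydroxy-4,6-dimethyl-6-[(2R)-2-methyl-10-phenyldecyl]-1,2-dioxan-3-yl]acetic acid | C[C@H](CCCCCCCCc1ccccc1)C[C@@]1(C)C[C@@H](C)[C@](O)(CC(=O)O)OO1 | target

## Step count and risks

Total: 8 steps. Longest linear sequence: 7 steps (1, 2, 3, 4, 6, 7, 8); step 5 is a one-step branch.

**Step 7 (proposed new method).**
- What may go wrong: the open keto acid may be too sparsely populated for CO2 loss at temperatures the peroxide tolerates. Prolonged acid may ionise the tertiary C6–O bond or dehydrate the hemiketal. The β-hydroxy ketone of the open form may eliminate water. The C6 epimers may resolve poorly on the column.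
- Fallback (known reactions only, decarboxylation moved ahead of the peroxide): it sets out from 9 and 14. Ene-type allylic chlorination of 9 (Ca(OCl)2, CO2, CH2Cl2/H2O) should give (4R)-2-(chloromethyl)-4-methyl-12-phenyldodec-1-ene F1; its double-bond isomer converges later. C-alkylation of 14 with F1 (K2CO3, NaI, acetone) gives tert-butyl (6R)-2-[3-(tert-butoxy)propanoyl]-2,6-dimethyl-4-methylidene-14-phenyltetradecanoate F2. Wet TFA then cleaves both tert-butyl groups and decarboxylates an ordinary β-keto acid to (8R)-1-hydroxy-4,8-dimethyl-6-methylidene-16-phenylhexadecan-3-one F3. Mukaiyama–Isayama hydroperoxysilylation (Co(acac)2, divalent cobalt, Et3SiH, O2) places the peroxide on the tertiary C6 to give (8R)-1-hydroxy-4,6,8-trimethyl-16-phenyl-6-[(triethylsilyl)peroxy]hexadecan-3-one F4. Mild aqueous acid removes the silyl group and the hydroperoxide closes on the ketone. The route is rejoined at 18 after the same HPLC separation.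

**Step 6 (key step).**
- What may go wrong: the hindered α-branched keto ester may be oxidised slowly, and the non-activated alkene may capture the radical inefficiently, giving low conversion. The peroxyl radical may abstract hydrogen from the chain instead of being reduced. Oxygen capture at C6 is unselective, so about half of the material is expected in the unwanted C6 series.
- Assignment: the 4,6-relationship follows from the NOE between the axial C6 methyl and the axial C4–H; the C6/C8 relationship is assigned by comparing 20 with the data of the natural substance.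
- Fallback (two-electron construction of C4–C5, then a separate peroxidation): it sets out from 9 and 14 and passes through chloride F1 and alkylated keto ester F2 as described for step 7. F2 is then hydroperoxysilylated directly (Co(acac)2, Et3SiH, O2) to tert-butyl (6R)-2-[3-(tert-butoxy)propanoyl]-2,4,6-trimethyl-14-phenyl-4-[(triethylsilyl)peroxy]tetradecanoate F5. Mild acid desilylation lets the hydroperoxide close on the ketone, and the route is rejoined at 16.

**Step 8.**
- What may go wrong: aldehyde 19 may open to an enolised β-keto aldehyde and be diverted. The product may lose C1 by decarboxylation through its open form during acidic extraction.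
- Fallback (the ring is locked before the oxidation): it sets out from 18. Acid-catalysed exchange in MeOH (pyridinium 4-methylbenzenesulfonate, rt) gives 2-[(3S,4R,6S)-3-methoxy-4,6-dimethyl-6-[(2R)-2-methyl-10-phenyldecyl]-1,2-dioxan-3-yl]ethan-1-ol F6. The same TEMPO/chlorite oxidation then acts on a ketal that cannot open and gives 2-[(3S,4R,6S)-3-methoxy-4,6-dimethyl-6-[(2R)-2-methyl-10-phenyldecyl]-1,2-dioxan-3-yl]acetic acid F7. Brief hydrolysis in dilute aqueous acid at 0 °C, through the peroxycarbenium ion, rejoins the route at 20.

**Step 5.**
- What may go wrong: the strongly basic enolate may deprotonate acyl imidazole 12 or trigger β-elimination of tert-butoxide instead of acylating, lowering conversion.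
- Fallback (neutral decarboxylative acylation, Masamune–Brooks type): it sets out from 11 and 10. Enolate 13 is carboxylated with CO2 to 3-(tert-butoxy)-2-methyl-3-oxopropanoic acid F8. Its magnesium salt (MgCl2, Et3N, MeCN) is acylated by 12 at rt with loss of CO2, and the route is rejoined at 14.

## Further compounds

F1 | step 7 | (4R)-2-(chloromethyl)-4-methyl-12-phenyldodec-1-ene | C[C@H](CCCCCCCCc1ccccc1)CC(=C)CCl
F2 | step 7 | tert-butyl (6R)-2-[3-(tert-butoxy)propanoyl]-2,6-dimethyl-4-methylidene-14-phenyltetradecanoate | C[C@H](CCCCCCCCc1ccccc1)CC(=C)CC(C)(C(=O)OC(C)(C)C)C(=O)CCOC(C)(C)C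
F3 | step 7 | (8R)-1-hydroxy-4,8-dimethyl-6-methylidene-16-phenylhexadecan-3-one | C[C@H](CCCCCCCCc1ccccc1)CC(=C)CC(C)C(=O)CCO
F4 | step 7 | (8R)-1-hydroxy-4,6,8-trimethyl-16-phenyl-6-[(triethylsilyl)peroxy]hexadecan-3-one | C[C@H](CCCCCCCCc1ccccc1)CC(C)(OO[Si](CC)(CC)CC)CC(C)C(=O)CCO
F5 | step 6 | tert-butyl (6R)-2-[3-(tert-butoxy)propanoyl]-2,4,6-trimethyl-14-phenyl-4-[(triethylsilyl)peroxy]tetradecanoate | C[C@H](CCCCCCCCc1ccccc1)CC(C)(OO[Si](CC)(CC)CC)CC(C)(C(=O)OC(C)(C)C)C(=O)CCOC(C)(C)C
F6 | step 8 | 2-[(3S,4R,6S)-3-methoxy-4,6-dimethyl-6-[(2R)-2-methyl-10-phenyldecyl]-1,2-dioxan-3-yl]ethan-1-ol | C[C@H](CCCCCCCCc1ccccc1)C[C@@]1(C)C[C@@H](C)[C@](OC)(CCO)OO1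
F7 | step 8 | 2-[(3S,4R,6S)-3-methoxy-4,6-dimethyl-6-[(2R)-2-methyl-10-phenyldecyl]-1,2-dioxan-3-yl]acetic acid | C[C@H](CCCCCCCCc1ccccc1)C[C@@]1(C)C[C@@H](C)[C@](OC)(CC(=O)O)OO1
F8 | step 5 | 3-(tert-butoxy)-2-methyl-3-oxopropanoic acid | CC(C(=O)O)C(=O)OC(C)(C)C
A1 | alternative 1 | methyl (4R,6E,8R)-3-hydroperoxy-3-methoxy-4,6,8-trimethyl-16-phenylhexadec-6-enoate | C[C@H](CCCCCCCCc1ccccc1)/C=C(\C)C[C@@H](C)C(OC)(OO)CC(=O)OC
A2 | alternative 1 | methyl 2-[6-[1-(acetoxymercurio)-2-methyl-10-phenyldecyl]-3-methoxy-4,6-dimethyl-1,2-dioxan-3-yl]acetate | C[C@H](CCCCCCCCc1ccccc1)[C@H]([Hg]OC(C)=O)[C@@]1(C)C[C@@H](C)[C@](OC)(CC(=O)OC)OO1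
A3 | alternative 2 | (4R)-2-methoxy-4-methyl-12-phenyl-2-[(trimethylsilyl)peroxy]dodecane | C[C@H](CCCCCCCCc1ccccc1)CC(C)(OC)OO[Si](C)(C)C
A4 | alternative 2 | tert-butyldimethyl{2-[(2R)-2-methyl-1-(trimethylsilyloxy)cyclopropyl]ethoxy}silane | C1[C@@H](C)C1(CCO[Si](C)(C)C(C)(C)C)O[Si](C)(C)C
A5 | alternative 2 | 3-[2-(tert-butyldimethylsilyloxy)ethyl]-4,6-dimethyl-6-[(2R)-2-methyl-10-phenyldecyl]-3-(trimethylsilyloxy)-1,2-dioxane | C[C@H](CCCCCCCCc1ccccc1)C[C@@]1(C)C[C@@H](C)[C@](O[Si](C)(C)C)(CCO[Si](C)(C)C(C)(C)C)OO1
A6 | alternative 3 | 2,4-dimethyl-2-[(2R)-2-methyl-10-phenyldecyl]cyclobutan-1-one (ring diastereomers) | C[C@H](CCCCCCCCc1ccccc1)CC1(C)CC(C)C1=O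
A7 | alternative 3 | tert-butyl 2-[1-hydroxy-2,4-dimethyl-2-[(2R)-2-methyl-10-phenyldecyl]cyclobutyl]acetate (ring diastereomers) | C[C@H](CCCCCCCCc1ccccc1)CC1(C)CC(C)C1(O)CC(=O)OC(C)(C)C
A8 | alternative 3 | tert-butyl 2-[(3S,4R,6S)-3-hydroxy-4,6-dimethyl-6-[(2R)-2-methyl-10-phenyldecyl]-1,2-dioxan-3-yl]acetate | C[C@H](CCCCCCCCc1ccccc1)C[C@@]1(C)C[C@@H](C)[C@](O)(CC(=O)OC(C)(C)C)OO1
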